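The plan builds the hydroquinone ring last instead of coupling a preformed arene. The benzene ring is cut into a terminal furyl alkyne (C2, C3), a 2-silylvinyl(methoxy)carbene of chromium (C4, C5, C6) and one CO ligand (C1). One benzannulation forms three C–C bonds and the ring. It exploits the target's pattern of oxygen at C1 and C4 with the furan at C2: the two oxygens are para because one comes from CO and the other from the carbene methoxy group, and the furan ends ortho to the former. The product is a masked hydroquinone, released by oxidation to the quinone and reduction. The alkyne partner is the complete 2-ethynylfuran already carrying the (S)-furylic senecioate at C4.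

Key step: step 9

Remark: the senecioate is installed only after acetal cleavage and alkyne formation, so that the ester never meets aqueous acid or K2CO3/MeOH. The 3-furyl group is assumed to act as the large substituent in the oxazaborolidine reduction, and the configuration of 8 should be confirmed (Mosher esters) before going on.

Step 1
Reactants: 1 4-bromofuran-2-carbaldehyde
Product: 2 2-(4-bromofuran-2-yl)-1,3-dioxolane
Conditions: ethylene glycol (3 equiv), TsOH·H2O (5 mol %), toluene, reflux, Dean–Stark
Reagents that add atoms: ethylene glycol, OCCO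
Why: Acid-catalysed acetalisation with azeotropic removal of water masks the aldehyde so that the ring can later be lithiated and a ketone reduced in its presence.

Step 2
Reactants: 3 4-methylpent-3-enoic acid
Product: 5 N-methoxy-N,4-dimethylpent-3-enamide, via acyl imidazolide 4 (not isolated)
Conditions: CDI (1.1 equiv), CH2Cl2, 0 °C → rt; then MeNHOMe·HCl (1.2 equiv), rt
Reagents that add atoms: N,O-dimethylhydroxylamine hydrochloride, CNOC.Cl
Why: Carbonyldiimidazole activation and aminolysis (Weinreb amide formation) proceed without strong base, so the β,γ-double bond should not move into conjugation.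

Step 3
Reactants: 2 2-(4-bromofuran-2-yl)-1,3-dioxolane; 5 N-methoxy-N,4-dimethylpent-3-enamide
Product: 7 1-[5-(1,3-dioxolan-2-yl)furan-3-yl]-4-methylpent-3-en-1-one, via furyllithium 6 (not isolated)
Conditions: n-BuLi (1.05 equiv), THF, −78 °C, 20 min; then 5, −78 → −40 °C; sat. aq NH4Cl
Reagents that add atoms: none
Why: Bromine–lithium exchange at −78 °C outruns ring deprotonation and lithium migration to the α-position, and the Weinreb amide holds the adduct as a chelated tetrahedral intermediate so that the β,γ-unsaturated ketone appears only on the buffered quench (Weinreb ketone synthesis).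

Step 4
Reactants: 7 1-[5-(1,3-dioxolan-2-yl)furan-3-yl]-4-methylpent-3-en-1-one
Product: 8 (S)-1-[5-(1,3-dioxolan-2-yl)furan-3-yl]-4-methylpent-3-en-1-ol
Conditions: (R)-2-methyl-CBS-oxazaborolidine (15 mol %), catecholborane (1.6 equiv), toluene, −78 °C; MeOH quench, aq NaOH wash
Reagents that add atoms: none
Why: In this Corey–Bakshi–Shibata reduction the ketone should bind the (R)-oxazaborolidine–borane pair with the furyl group (the larger, π-type substituent) turned away from the catalyst, so hydride reaches the face giving the (S)-carbinol, as the (R)-catalyst does for aryl alkyl ketones, while catecholborane at −78 °C leaves the trisubstituted alkene and the acetal alone.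

Step 5
Reactants: 8 (S)-1-[5-(1,3-dioxolan-2-yl)furan-3-yl]-4-methylpent-3-en-1-ol
Product: 9 4-[(S)-1-hydroxy-4-methylpent-3-en-1-yl]furan-2-carbaldehyde
Conditions: PPTS (0.2 equiv), acetone/H2O (9:1), 40 °C
Reagents that add atoms: water, O
Why: Mild acid hydrolysis of the furfural-type acetal is fast because the furan stabilises the oxocarbenium ion, and the free furylic alcohol should ionise far less readily than an ester would, so the stereocenter should be kept.

Step 6
Reactants: 9 4-[(S)-1-hydroxy-4-methylpent-3-en-1-yl]furan-2-carbaldehyde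
Product: 10 (S)-1-(5-ethynylfuran-3-yl)-4-methylpent-3-en-1-ol
Conditions: dimethyl (1-diazo-2-oxopropyl)phosphonate (1.3 equiv), K2CO3 (2 equiv), MeOH, 0 °C → rt
Reagents that add atoms: dimethyl (1-diazo-2-oxopropyl)phosphonate, CC(=O)C(=[N+]=[N-])P(=O)(OC)OC
Why: Ohira–Bestmann homologation converts the non-enolisable furaldehyde into the terminal alkyne through a diazoalkene and 1,2-hydrogen shift, and the basic methanol is harmless because no ester is present yet.

Step 7
Reactants: 10 (S)-1-(5-ethynylfuran-3-yl)-4-methylpent-3-en-1-ol
Product: 11 (S)-1-(5-ethynylfuran-3-yl)-4-methylpent-3-en-1-yl 3-methylbut-2-enoate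
Conditions: 3-methylbut-2-enoic acid (1.5 equiv), DCC (1.5 equiv), DMAP (0.2 equiv), CH2Cl2, 0 °C → rt
Reagents that add atoms: 3-methylbut-2-enoic acid, CC(C)=CC(=O)O
Why: Steglich esterification acylates the alcohol oxygen with retention at carbon and avoids the acid chloride/amine conditions that deconjugate senecioates through a vinylketene.

Step 8
Reactants: 12 (E)-(2-bromovinyl)trimethylsilane; 13 chromium hexacarbonyl
Product: 16 pentacarbonyl[methoxy((E)-2-(trimethylsilyl)ethenyl)carbene]chromium, via vinyllithium 14 (not isolated), via lithium acylchromate 15 (not isolated)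
Conditions: t-BuLi (2.0 equiv), Et2O, −78 °C; Cr(CO)6, Et2O, −78 °C → rt; then MeOTf, CH2Cl2, 0 °C → rt
Reagents that add atoms: methyl trifluoromethanesulfonate, COS(=O)(=O)C(F)(F)F
Why: Halogen–lithium exchange gives the configurationally stable (E)-vinyllithium, which adds to a CO ligand of Cr(CO)6, and O-methylation of the resulting acylchromate completes the Fischer carbene synthesis.

Step 9
Reactants: 11 (S)-1-(5-ethynylfuran-3-yl)-4-methylpent-3-en-1-yl 3-methylbut-2-enoate; 16 pentacarbonyl[methoxy((E)-2-(trimethylsilyl)ethenyl)carbene]chromium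
Product: 18 (S)-1-[5-(5-methoxy-2-(trimethylsilyloxy)phenyl)furan-3-yl]-4-methylpent-3-en-1-yl 3-methylbut-2-enoate, via arene tricarbonylchromium complex 17 (not isolated)
Conditions: 16 (1.4 equiv), degassed THF (0.05 M), 50 °C, Ar; then air, rt; filtration through Celite and rapid passage over Et3N-deactivated silica
Reagents that add atoms: none
Why: Thermal loss of one CO from the zerovalent chromium carbene 16 lets the alkyne of 11 coordinate and insert into the Cr=C bond; CO insertion gives a metal-bound dienylketene that cyclises to a 6-silylcyclohexa-2,4-dienone, and a 1,3-shift of silicon from carbon to oxygen aromatises it to the aryl silyl ether, first as its Cr(CO)3 complex 17, which air frees from the metal. The closest known reaction type is the Dötz benzannulation of alkenyl(alkoxy)carbene chromium complexes with terminal alkynes, in the variant where a 2-silylvinyl complex stands in for the unstable parent vinyl complex. The benzene ring closes by 6π-electrocyclisation of the dienylketene, joining the former CO carbon to the silyl-bearing vinyl carbon after the alkyne carbon–carbene carbon and alkyne carbon–CO carbon bonds are in place. No stereocenter is made, and the (S)-furylic ester lies far from the reacting atoms in a neutral medium, so it should pass through unchanged. The step needs one sense of alkyne insertion, which the terminal alkyne secures sterically: its CH carbon bonds to the carbene carbon and the furyl-bearing carbon ends next to the CO-derived carbon, putting the furan ortho to the silyloxy group and the methoxy group para to it. Alkenyl complexes favour phenol formation over cyclobutenone or furan by-products, and the trisubstituted alkene and the β,β-disubstituted acrylate should not react with the carbene at 50 °C.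

Step 10
Reactants: 18 (S)-1-[5-(5-methoxy-2-(trimethylsilyloxy)phenyl)furan-3-yl]-4-methylpent-3-en-1-yl 3-methylbut-2-enoate
Product: 19 (S)-1-[5-(3,6-dioxocyclohexa-1,4-dien-1-yl)furan-3-yl]-4-methylpent-3-en-1-yl 3-methylbut-2-enoate
Conditions: (NH4)2Ce(NO3)6 (2.3 equiv), MeCN/H2O (3:1), 0 °C, 10 min
Reagents that add atoms: water, O
Why: Tetravalent cerium removes two electrons from the para-dioxygenated ring, water attacks the methoxy-bearing carbon and methanol and the labile silyl group are lost (oxidative demethylation of a hydroquinone ether to the quinone); this should be fast enough at 0 °C to spare the furan, the alkene and the furylic ester, and any silyl ether already hydrolysed to the phenol converges on the same quinone.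

Step 11
Reactants: 19 (S)-1-[5-(3,6-dioxocyclohexa-1,4-dien-1-yl)furan-3-yl]-4-methylpent-3-en-1-yl 3-methylbut-2-enoate
Product: 20 (S)-1-[5-(2,5-dihydroxyphenyl)furan-3-yl]-4-methylpent-3-en-1-yl 3-methylbut-2-enoate
Conditions: Na2S2O4 (excess, aq), EtOAc, rt, Ar
Reagents that add atoms: none
Why: Dithionite reduction of the 1,4-benzoquinone to the hydroquinone runs under near-neutral two-phase conditions that should not touch the ester, the alkenes or the stereocenter.

Compound list
1 | 4-bromofuran-2-carbaldehyde | O=Cc1cc(Br)co1 | starting material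
2 | 2-(4-bromofuran-2-yl)-1,3-dioxolane | Brc1coc(C2OCCO2)c1 | intermediate
3 | 4-methylpent-3-enoic acid | CC(C)=CCC(=O)O | starting material
4 | 1-(imidazol-1-yl)-4-methylpent-3-en-1-one (acyl imidazolide) | CC(C)=CCC(=O)n1ccnc1 | intermediate
5 | N-methoxy-N,4-dimethylpent-3-enamide | CC(C)=CCC(=O)N(C)OC | intermediate
6 | [5-(1,3-dioxolan-2-yl)furan-3-yl]lithium | [Li]c1coc(C2OCCO2)c1 | intermediate
7 | 1-[5-(1,3-dioxolan-2-yl)furan-3-yl]-4-methylpent-3-en-1-one | CC(C)=CCC(=O)c1coc(C2OCCO2)c1 | intermediate
8 | (S)-1-[5-(1,3-dioxolan-2-yl)furan-3-yl]-4-methylpent-3-en-1-ol | CC(C)=CC[C@H](O)c1coc(C2OCCO2)c1 | intermediate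
9 | 4-[(S)-1-hydroxy-4-methylpent-3-en-1-yl]furan-2-carbaldehyde | CC(C)=CC[C@H](O)c1coc(C=O)c1 | intermediate
10 | (S)-1-(5-ethynylfuran-3-yl)-4-methylpent-3-en-1-ol | CC(C)=CC[C@H](O)c1coc(C#C)c1 | intermediate
11 | (S)-1-(5-ethynylfuran-3-yl)-4-methylpent-3-en-1-yl 3-methylbut-2-enoate | CC(C)=CC[C@H](OC(=O)C=C(C)C)c1coc(C#C)c1 | intermediate
12 | (E)-(2-bromovinyl)trimethylsilane | C[Si](C)(C)/C=C/Br | starting material
13 | chromium hexacarbonyl, Cr(CO)6 | O=C=[Cr](=C=O)(=C=O)(=C=O)(=C=O)=C=O | starting material
14 | (E)-[2-(trimethylsilyl)ethenyl]lithium | [Li]/C=C/[Si](C)(C)C | intermediate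
15 | lithium pentacarbonyl[(E)-3-(trimethylsilyl)prop-2-enoyl]chromate | [Li+].[O-]C(/C=C/[Si](C)(C)C)=[Cr](=C=O)(=C=O)(=C=O)(=C=O)=C=O | intermediate
16 | pentacarbonyl[methoxy((E)-2-(trimethylsilyl)ethenyl)carbene]chromium | COC(/C=C/[Si](C)(C)C)=[Cr](=C=O)(=C=O)(=C=O)(=C=O)=C=O | intermediate
17 | tricarbonylchromium complex of 18, Cr(CO)3 bound η6 to the new benzene ring (written as two fragments) | CC(C)=CC[C@H](OC(=O)C=C(C)C)c1coc(-c2cc(OC)ccc2O[Si](C)(C)C)c1.O=C=[Cr](=C=O)=C=O | intermediate
18 | (S)-1-[5-(5-methoxy-2-(trimethylsilyloxy)phenyl)furan-3-yl]-4-methylpent-3-en-1-yl 3-methylbut-2-enoate | CC(C)=CC[C@H](OC(=O)C=C(C)C)c1coc(-c2cc(OC)ccc2O[Si](C)(C)C)c1 | intermediate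
19 | (S)-1-[5-(3,6-dioxocyclohexa-1,4-dien-1-yl)furan-3-yl]-4-methylpent-3-en-1-yl 3-methylbut-2-enoate (furylbenzoquinone) | CC(C)=CC[C@H](OC(=O)C=C(C)C)c1coc(C2=CC(=O)C=CC2=O)c1 | intermediate
20 | (S)-1-[5-(2,5-dihydroxyphenyl)furan-3-yl]-4-methylpent-3-en-1-yl 3-methylbut-2-enoate | CC(C)=CC[C@H](OC(=O)C=C(C)C)c1coc(-c2cc(O)ccc2O)c1 | target

Total step count: 11.
Longest linear sequence: 9 steps (1 → 2 → 7 → 8 → 9 → 10 → 11 → 18 → 19 → 20, that is steps 1, 3, 4, 5, 6, 7, 9, 10 and 11).

Steps most likely to fail

Step 9. The electron-rich furyl alkyne may oligomerise at the metal, CO insertion may be incomplete, or hydrogen may shift in place of silicon so that silicon stays on carbon. The fallback buys the benzene ring instead of building it. It sets out from Weinreb amide 5 and comes back to the route at quinone 19. 2,4-Dibromofuran would be coupled at its more reactive C2–Br bond with 2,5-dimethoxyphenylboronic acid (Pd(PPh3)4, Na2CO3, DME/H2O, 80 °C, Suzuki–Miyaura coupling) to give 4-bromo-2-(2,5-dimethoxyphenyl)furan F1. Bromine–lithium exchange (n-BuLi, THF, −78 °C) and acylation with 5 should give 1-[5-(2,5-dimethoxyphenyl)furan-3-yl]-4-methylpent-3-en-1-one F2. Oxazaborolidine reduction as in step 4 should give (S)-1-[5-(2,5-dimethoxyphenyl)furan-3-yl]-4-methylpent-3-en-1-ol F3. Steglich esterification as in step 7 should give (S)-1-[5-(2,5-dimethoxyphenyl)furan-3-yl]-4-methylpent-3-en-1-yl 3-methylbut-2-enoate F4. Oxidative demethylation of F4 with (NH4)2Ce(NO3)6 in MeCN/H2O at 0 °C should then deliver 19.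

Step 10. The single-electron oxidant may over-oxidise the electron-rich furan, or the furylic ester may ionise in the acidic cerium medium. The fallback sets out from silyl ether 18 and comes back at quinone 19. Brief stirring of 18 with 5% aqueous citric acid in THF at 0 °C should free (S)-1-[5-(2-hydroxy-5-methoxyphenyl)furan-3-yl]-4-methylpent-3-en-1-yl 3-methylbut-2-enoate F5. This phenol would then be oxidised with PhI(OAc)2 (1.1 equiv) in MeCN/H2O at 0 °C, a two-electron hypervalent iodine oxidation of a 4-methoxyphenol that passes through ligand exchange at the phenol oxygen and loss of methanol. That medium is nearly neutral and holds no metal oxidant.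

Step 3. The furyllithium may take a proton from the acidic α-CH2 of the amide instead of adding, lithium may migrate to the α-position of the furan, or the β,γ-enone may slip into conjugation on work-up. The fallback sets out from bromide 2 and comes back at alcohol 8, so it also replaces the ketone reduction of step 4 should its facial selectivity prove poor.
- The furyllithium from 2 would be quenched with DMF to give 5-(1,3-dioxolan-2-yl)furan-3-carbaldehyde F6.
- Brown allylation with (−)-Ipc2B(allyl), made from (−)-Ipc2BOMe (the reagent derived from (+)-α-pinene) and allylmagnesium bromide, in Et2O at −78 °C with NaOH/H2O2 work-up should give (S)-1-[5-(1,3-dioxolan-2-yl)furan-3-yl]but-3-en-1-ol F7. The sense is predicted from the (S)-carbinol this reagent gives with benzaldehyde.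
- Cross-metathesis of F7 with excess 2-methylbut-2-ene (second-generation Grubbs catalyst, CH2Cl2, 40 °C) should turn the allyl group into the prenyl group and give 8.

Further compounds
F1 | step 9 | 4-bromo-2-(2,5-dimethoxyphenyl)furan | COc1ccc(OC)c(-c2cc(Br)co2)c1
F2 | step 9 | 1-[5-(2,5-dimethoxyphenyl)furan-3-yl]-4-methylpent-3-en-1-one | CC(C)=CCC(=O)c1coc(-c2cc(OC)ccc2OC)c1
F3 | step 9 | (S)-1-[5-(2,5-dimethoxyphenyl)furan-3-yl]-4-methylpent-3-en-1-ol | CC(C)=CC[C@H](O)c1coc(-c2cc(OC)ccc2OC)c1
F4 | step 9 | (S)-1-[5-(2,5-dimethoxyphenyl)furan-3-yl]-4-methylpent-3-en-1-yl 3-methylbut-2-enoate | CC(C)=CC[C@H](OC(=O)C=C(C)C)c1coc(-c2cc(OC)ccc2OC)c1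
F5 | step 10 | (S)-1-[5-(2-hydroxy-5-methoxyphenyl)furan-3-yl]-4-methylpent-3-en-1-yl 3-methylbut-2-enoate | CC(C)=CC[C@H](OC(=O)C=C(C)C)c1coc(-c2cc(OC)ccc2O)c1
F6 | step 3 | 5-(1,3-dioxolan-2-yl)furan-3-carbaldehyde | O=Cc1coc(C2OCCO2)c1
F7 | step 3 | (S)-1-[5-(1,3-dioxolan-2-yl)furan-3-yl]but-3-en-1-ol | C=CC[C@H](O)c1coc(C2OCCO2)c1
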